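**Assumptions.** The target has no stereocentres, so "single enantiomer" is vacuous. Its only stereochemistry is five E-trisubstituted alkenes, which come unchanged from all-E hexaprenol (the terminal alkene has no stereochemistry). The structure is 3-hexaprenyl-2,8-dimethyl-1,4-naphthoquinone, with the aromatic methyl peri to the C1 carbonyl next to the C2-methyl. I assume all-E hexaprenol (C30) can be bought as a specialty isoprenoid, and that the thermal Diels–Alder gives the desired regioisomer as the major product. Reagents and solvents are not numbered.

**Retrosynthesis**
- The quinone comes from oxidation of the hydroquinone, which comes from Friedel–Crafts-type C3-allylation of 2,8-dimethylnaphthalene-1,4-diol with all-E hexaprenol. The five E-alkenes are carried in intact.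
- The diol comes from reduction of 2,8-dimethyl-1,4-naphthoquinone.
- That quinone comes from aromatisation of the Diels–Alder adduct of toluquinone and (E)-piperylene.
- The only ring formed is the benzo ring, in the Diels–Alder step. The quinone ring is already present in toluquinone.

**Route**

**Step 1**
Reactants: 1 (2-methyl-1,4-benzoquinone, toluquinone); 2 ((E)-penta-1,3-diene, piperylene)
Product: 3 (cis-2,8-dimethyl-4a,5,8,8a-tetrahydronaphthalene-1,4-dione, racemic)
Conditions: 2 (3 equiv), PhMe, sealed tube, 80 °C, 24 h
Reagents that add atoms: none
Why: Normal-demand Diels–Alder occurs at the unsubstituted C5=C6 bond of toluquinone, the more accessible alkene. The carbonyl next to the methyl (C1) is the more electron-poor one, so the diene's methyl-bearing terminus bonds "ortho" to it, which puts the ring methyl at C8. The cis ring fusion is set suprafacially. All new sp3 centres are removed in Step 2, so their configuration does not matter.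

**Step 2**
Reactants: 3
Product: 4 (2,8-dimethylnaphthalene-1,4-dione)
Conditions: DDQ (2.5 equiv), 1,4-dioxane, 80 °C, 3 h
Reagents that add atoms: none
Why: Acid-catalysed enolisation gives the 5,8-dihydronaphthohydroquinone. DDQ oxidises this to the dihydroquinone and then dehydrogenates the 1,4-cyclohexadiene ring, driven by aromatisation (oxidative aromatisation). The ring-fusion stereocentres and the C8 stereocentre are destroyed here.

**Step 3**
Reactants: 4
Product: 5 (2,8-dimethylnaphthalene-1,4-diol)
Conditions: Na2S2O4, THF/H2O, rt, 30 min; extract under Ar and use immediately
Reagents that add atoms: none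
Why: Dithionite reduces the quinone to the hydroquinone. C3 is the only free position on the electron-rich ring, so the next step has a single site to attack.

**Step 4**
Reactants: 5 (2 equiv); 6 ((2E,6E,10E,14E,18E)-hexaprenol)
Product: 7 (3-[(2E,6E,10E,14E,18E)-3,7,11,15,19,23-hexamethyltetracosa-2,6,10,14,18,22-hexaen-1-yl]-2,8-dimethylnaphthalene-1,4-diol)
Conditions: BF3·OEt2 (0.3 equiv), dioxane, 50 °C, Ar, dark, 1 h
Reagents that add atoms: none
Why: BF3 ionises the allylic alcohol to a prenyl cation. This alkylates the hydroquinone ortho to the C4-OH at C3 (Friedel–Crafts allylation), the only open activated position. Attack at the primary terminus keeps the C2'=C3' alkene E. Excess diol suppresses dialkylation and chroman formation.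

**Step 5**
Reactants: 7
Product: 8 (target, 3-hexaprenyl-2,8-dimethyl-1,4-naphthoquinone)
Conditions: Ag2O, Et2O, anhydrous Na2SO4, rt, dark, 1 h
Reagents that add atoms: none
Why: Ag2O gives mild oxidation of hydroquinone to quinone. It leaves the six isolated trisubstituted alkenes untouched, and no stereocentres are involved.

**Checks.** Every atom in Steps 1–5 is accounted for. The Step 1 adduct 3 is C12H14O2 (C7H6O2 + C5H8). The methyl positions in 4 and 7 match the target SMILES: C2-Me next to C1=O, C8-Me on the carbon adjacent to C8a, and the chain at C3. The chain in 6 matches the target's six isoprene units with the same E descriptors. Mild, non-acidic conditions are used after the chain is attached, except for the single BF3 step.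

**Compound list**
1 | 2-methyl-1,4-benzoquinone | CC1=CC(=O)C=CC1=O | starting material
2 | (E)-penta-1,3-diene | C/C=C/C=C | starting material
3 | cis-2,8-dimethyl-4a,5,8,8a-tetrahydronaphthalene-1,4-dione (racemic, relative stereochemistry not needed) | CC1=CC(=O)C2CC=CC(C)C2C1=O | intermediate
4 | 2,8-dimethylnaphthalene-1,4-dione | CC1=CC(=O)c2cccc(C)c2C1=O | intermediate
5 | 2,8-dimethylnaphthalene-1,4-diol | Cc1cc(O)c2cccc(C)c2c1O | intermediate
6 | (2E,6E,10E,14E,18E)-hexaprenol | CC(C)=CCC/C(C)=C/CC/C(C)=C/CC/C(C)=C/CC/C(C)=C/CC/C(C)=C/CO | starting material
7 | 3-hexaprenyl-2,8-dimethylnaphthalene-1,4-diol | CC(C)=CCC/C(C)=C/CC/C(C)=C/CC/C(C)=C/CC/C(C)=C/CC/C(C)=C/Cc1c(C)c(O)c2c(C)cccc2c1O | intermediate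
8 | 3-hexaprenyl-2,8-dimethyl-1,4-naphthoquinone | CC(C)=CCC/C(C)=C/CC/C(C)=C/CC/C(C)=C/CC/C(C)=C/CC/C(C)=C/CC1=C(C)C(=O)c2c(C)cccc2C1=O | target

**Totals.** 5 steps in total, and the longest linear sequence is 5 steps.

**Three steps most likely to fail**
1. **Step 1 (regiochemistry).** Toluquinone with a 1-substituted diene can give 2,5- and 2,8-dimethyl adducts, and some attack at the methylated C2=C3 bond.
   - Fallback: change the approach to a regio-defined benzannulation, such as a Hauser–Kraus annulation of a 7-methylphthalide-derived anion. Here the phthalide fixes the peri-methyl position, and the C2 methyl is set by the acceptor.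
2. **Step 4 (allylation).** Typical yields are 30–45%, with E/Z scrambling, chroman cyclisation and dialkylation as side reactions.
   - Fallback: brominate quinone 4 at C3, reduce it and protect it as the bis-MOM ether. Then do Li–Br exchange and a CuI-mediated SN2 coupling with hexaprenyl bromide (from 6 and PBr3). Finally deprotect and oxidise. This fixes regiochemistry and chain geometry with no cation.
3. **Step 2 (aromatisation).** DDQ can leave the 5,8-dihydroquinone or over-oxidise the electron-rich diene.
   - Fallback: use a stepwise sequence. Brominate adduct 3 (Br2, then DBU dehydrobromination), or isomerise and air-oxidise it with KOH/EtOH/O2 to the dihydroquinone, then aromatise over Pd/C.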